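The route rests on the C6–C7 bond (germacrane numbering; C6 is the lactone carbinol carbon, C7 the butenolide β-carbon), which belongs to both the ten-membered carbocycle and the butenolide. With C7 as the iodine-bearing carbon of a (Z)-β-iodoacrylate and C6 as an α,β-epoxy aldehyde, one CrCl2/NiCl2-mediated alkenyl addition closes the carbocycle, sets the C6 carbinol under Felkin–Anh control of the 4,5-epoxide, and lets the alkoxide lactonise onto the cis ester. The precursor is the fully functionalised open chain: both epoxides (two Sharpless epoxidations), the cis C2=C3 alkene (Stille union of two Z-alkenyl fragments), the C8 ester and the C13 acetate are in place, so cyclisation gives the target directly.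

Key step: step 17

Remarks and assumptions
- Numbering (germacrane, used throughout): C1 epoxide CH next to the alkene; C2=C3 cis alkene; C4 methyl-bearing epoxide carbon; C5 epoxide CH; C6 lactone carbinol; C7 butenolide β-carbon; C8 acyloxy carbon; C9 CH2; C10 hydroxymethyl-bearing epoxide carbon; C11 butenolide α-carbon; C12 lactone carbonyl; C13 acetoxymethyl carbon; C14 hydroxymethyl carbon; C15 methyl. O6, O8 and O14 are the oxygens on those carbons.
- Assumption: the side chain is (2R)-2-methylbutanoate as drawn, and (2R)-2-methylbutanoic acid is bought as the single enantiomer.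
- Assumption: the catalyst from Me2Zn and (R,R)-ProPhenol delivers the alkynyl group to the Re face of the aldehyde; the (S,S)-ligand would be used if the sense were opposite.
- The Z-trienes of steps 8–12 are kept at or below 0 °C and carried on promptly, because cis-trienes with allylic C–H bonds can undergo 1,7-hydrogen shifts.

Step 1
Reactants: 1 (2Z)-3-methylpent-2-en-4-yn-1-ol
Product: 2 triethyl{[(2Z)-3-methylpent-2-en-4-yn-1-yl]oxy}silane
Conditions: TESCl, imidazole, CH2Cl2, 0 °C
Reagents that add atoms: triethylsilyl chloride, CC[Si](Cl)(CC)CC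
Why: Standard O-silylation of a primary allylic alcohol, with the acid-labile TES group chosen so that O6 can later be freed while the TBS ether on O14 stays.

Step 2
Reactants: 2 triethyl{[(2Z)-3-methylpent-2-en-4-yn-1-yl]oxy}silane
Product: 4 tributyl[(3Z)-3-methyl-5-(triethylsilyloxy)pent-3-en-1-yn-1-yl]stannane, via lithium acetylide 3 (not isolated)
Conditions: n-BuLi, THF, −78 °C; then Bu3SnCl, −78 → 0 °C
Reagents that add atoms: tributyltin chloride, CCCC[Sn](Cl)(CCCC)CCCC
Why: Deprotonation of the terminal alkyne and substitution at tin by the acetylide (stannylation of an alkynyl metal) should proceed without touching the Z-alkene.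

Step 3
Reactants: 4 tributyl[(3Z)-3-methyl-5-(triethylsilyloxy)pent-3-en-1-yn-1-yl]stannane
Product: 6 tributyl[(1Z,3Z)-3-methyl-5-(triethylsilyloxy)penta-1,3-dien-1-yl]stannane, via alkenylzirconocene 5 (not isolated)
Conditions: Cp2Zr(H)Cl (1.3 equiv), THF, rt; then H2O
Reagents that add atoms: none
Why: Syn hydrozirconation of the stannylalkyne puts zirconium on the tin-bearing carbon and protonolysis of the C–Zr bond with retention leaves tin cis to the dienyl chain, so the new alkene (later C2=C3) is Z and the existing 4Z alkene is untouched.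

Step 4
Reactants: 7 prop-2-yn-1-ol; 8 allylmagnesium bromide
Product: 10 (2Z)-2-(iodomethylidene)pent-4-en-1-ol, via alkenylmagnesium chelate 9 (not isolated)
Conditions: allylMgBr (2.5 equiv), CuI (10 mol %), Et2O, 0 °C → rt; then I2, THF, −40 → 0 °C
Reagents that add atoms: iodine, I-I
Why: Chelation-controlled anti-carbomagnesiation of the propargylic alkoxide (allyl to the internal carbon, magnesium to the terminus and cis to CH2O in a five-membered chelate) followed by iodinolysis with retention should set the C1=C10 geometry, with iodine (later C2) cis to C14.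

Step 5
Reactants: 10 (2Z)-2-(iodomethylidene)pent-4-en-1-ol
Product: 11 tert-butyl{[(2Z)-2-(iodomethylidene)pent-4-en-1-yl]oxy}dimethylsilane
Conditions: TBSCl, imidazole, DMF, rt
Reagents that add atoms: tert-butyldimethylsilyl chloride, CC(C)(C)[Si](C)(C)Cl
Why: O-silylation blocks O14 (otherwise the aldehyde of step 6 would close to a lactol) with a group that outlasts the TES ether.

Step 6
Reactants: 11 tert-butyl{[(2Z)-2-(iodomethylidene)pent-4-en-1-yl]oxy}dimethylsilane
Product: 13 (3Z)-3-{[tert-butyl(dimethyl)silyl]oxymethyl}-4-iodobut-3-enal, via diol 12 (not isolated)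
Conditions: OsO4 (2 mol %), NaIO4 (4 equiv), 2,6-lutidine, dioxane/H2O (3:1), rt; crude aldehyde used at once
Reagents that add atoms: osmium tetroxide, O=[Os](=O)(=O)=O (its oxygen becomes the aldehyde oxygen; regenerated by sodium periodate, [Na+].[O-]I(=O)(=O)=O)
Why: Johnson–Lemieux cleavage, in which OsO4 should dihydroxylate the monosubstituted terminal alkene far faster than the electron-poor trisubstituted iodoalkene and periodate cleaves the diol to the C8 aldehyde.

Step 7
Reactants: 13 (3Z)-3-{[tert-butyl(dimethyl)silyl]oxymethyl}-4-iodobut-3-enal; 14 methyl prop-2-ynoate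
Product: 16 methyl (4S,6Z)-6-{[tert-butyl(dimethyl)silyl]oxymethyl}-4-hydroxy-7-iodohept-6-en-2-ynoate, via alkynylzinc 15 (not isolated)
Conditions: (R,R)-ProPhenol (20 mol %), Me2Zn (3 equiv), Ph3PO (40 mol %), toluene, 4 °C
Reagents that add atoms: none
Why: Catalytic asymmetric alkynylation of the aldehyde by the catalyst formed from Me2Zn and (R,R)-ProPhenol, whose ligand should direct the alkynylzinc to the Re face and so set C8 as S.

Step 8
Reactants: 6 tributyl[(1Z,3Z)-3-methyl-5-(triethylsilyloxy)penta-1,3-dien-1-yl]stannane; 16 methyl (4S,6Z)-6-{[tert-butyl(dimethyl)silyl]oxymethyl}-4-hydroxy-7-iodohept-6-en-2-ynoate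
Product: 17 methyl (4S,6Z,8Z,10Z)-6-{[tert-butyl(dimethyl)silyl]oxymethyl}-4-hydroxy-10-methyl-12-(triethylsilyloxy)dodeca-6,8,10-trien-2-ynoate
Conditions: Pd2(dba)3 (5 mol %), AsPh3 (20 mol %), CuI (10 mol %), NMP, rt, dark; product kept cold
Reagents that add atoms: none
Why: Stille coupling (oxidative addition of zerovalent palladium to the C1–I bond, tin-to-palladium transmetalation, reductive elimination) should form C1–C2 with retention at both alkenyl partners, fixing the 1(10)Z and 2Z geometries under neutral conditions that spare the ynoate and the free hydroxyl.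

Step 9
Reactants: 17 methyl (4S,6Z,8Z,10Z)-6-{[tert-butyl(dimethyl)silyl]oxymethyl}-4-hydroxy-10-methyl-12-(triethylsilyloxy)dodeca-6,8,10-trien-2-ynoate
Product: 19 methyl (2Z,4S,6Z,8Z,10Z)-6-{[tert-butyl(dimethyl)silyl]oxymethyl}-4-hydroxy-2-(hydroxymethyl)-3-iodo-10-methyl-12-(triethylsilyloxy)dodeca-2,6,8,10-tetraenoate, via magnesium iodoallenolate 18 (not isolated)
Conditions: MgI2 (2 equiv), CH2Cl2, −20 °C; then monomeric CH2O in THF (3 equiv), −20 → 0 °C
Reagents that add atoms: magnesium iodide, [Mg+2].[I-].[I-]; formaldehyde, C=O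
Why: Three-component halo-aldol (β-iodo Morita–Baylis–Hillman) reaction in which iodide adds to C7 of the magnesium-activated ynoate and the iodoallenolate is hydroxymethylated at C11 by formaldehyde bound to the magnesium held by O8, which should place C13 cis to C8 and the ester cis to iodine (7(11)Z), while any E isomer would lactonise onto O8 and be separated.

Step 10
Reactants: 19 methyl (2Z,4S,6Z,8Z,10Z)-6-{[tert-butyl(dimethyl)silyl]oxymethyl}-4-hydroxy-2-(hydroxymethyl)-3-iodo-10-methyl-12-(triethylsilyloxy)dodeca-2,6,8,10-tetraenoate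
Product: 20 methyl (2Z,4S,6Z,8Z,10Z)-2-(acetoxymethyl)-6-{[tert-butyl(dimethyl)silyl]oxymethyl}-4-hydroxy-3-iodo-10-methyl-12-(triethylsilyloxy)dodeca-2,6,8,10-tetraenoate
Conditions: AcCl (1.05 equiv), 2,4,6-collidine, CH2Cl2, −78 °C
Reagents that add atoms: acetyl chloride, CC(=O)Cl
Why: Kinetically controlled acylation should acetylate the primary allylic C13 hydroxyl in preference to the hindered secondary C8 hydroxyl.

Step 11
Reactants: 20 methyl (2Z,4S,6Z,8Z,10Z)-2-(acetoxymethyl)-6-{[tert-butyl(dimethyl)silyl]oxymethyl}-4-hydroxy-3-iodo-10-methyl-12-(triethylsilyloxy)dodeca-2,6,8,10-tetraenoate; 21 (2R)-2-methylbutanoic acid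
Product: 22 methyl (2Z,4S,6Z,8Z,10Z)-2-(acetoxymethyl)-6-{[tert-butyl(dimethyl)silyl]oxymethyl}-3-iodo-10-methyl-4-{[(2R)-2-methylbutanoyl]oxy}-12-(triethylsilyloxy)dodeca-2,6,8,10-tetraenoate
Conditions: DCC, DMAP (cat.), CH2Cl2, 0 °C → rt
Reagents that add atoms: none
Why: Steglich esterification acylates O8 without touching the C8 stereocentre, and the mild carbodiimide activation should not epimerise the α-stereocentre of the acid.

Step 12
Reactants: 22 methyl (2Z,4S,6Z,8Z,10Z)-2-(acetoxymethyl)-6-{[tert-butyl(dimethyl)silyl]oxymethyl}-3-iodo-10-methyl-4-{[(2R)-2-methylbutanoyl]oxy}-12-(triethylsilyloxy)dodeca-2,6,8,10-tetraenoate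
Product: 23 methyl (2Z,4S,6Z,8Z,10Z)-2-(acetoxymethyl)-6-{[tert-butyl(dimethyl)silyl]oxymethyl}-12-hydroxy-3-iodo-10-methyl-4-{[(2R)-2-methylbutanoyl]oxy}dodeca-2,6,8,10-tetraenoate
Conditions: PPTS (0.1 equiv), MeOH/CH2Cl2 (1:4), 0 °C
Reagents that add atoms: none
Why: Acid-catalysed methanolysis cleaves a primary TES ether much faster than a primary TBS ether, so only O6 should be freed.

Step 13
Reactants: 23 methyl (2Z,4S,6Z,8Z,10Z)-2-(acetoxymethyl)-6-{[tert-butyl(dimethyl)silyl]oxymethyl}-12-hydroxy-3-iodo-10-methyl-4-{[(2R)-2-methylbutanoyl]oxy}dodeca-2,6,8,10-tetraenoate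
Product: 24 methyl (2Z,4S,6Z,8Z)-2-(acetoxymethyl)-6-{[tert-butyl(dimethyl)silyl]oxymethyl}-9-[(2R,3S)-3-(hydroxymethyl)-2-methyloxiran-2-yl]-3-iodo-4-{[(2R)-2-methylbutanoyl]oxy}nona-2,6,8-trienoate
Conditions: Ti(OiPr)4 (0.3 equiv), L-(+)-DET (0.36 equiv), TBHP (2 equiv), 4 Å MS, CH2Cl2, −25 °C
Reagents that add atoms: tert-butyl hydroperoxide, CC(C)(C)OO
Why: Katsuki–Sharpless asymmetric epoxidation reacts only at the alkene allylic to the free hydroxyl (C4=C5), and L-(+)-tartrate should deliver oxygen to the face that gives the 4R,5S epoxide, as it does for other Z-configured 3,3-disubstituted allylic alcohols.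

Step 14
Reactants: 24 methyl (2Z,4S,6Z,8Z)-2-(acetoxymethyl)-6-{[tert-butyl(dimethyl)silyl]oxymethyl}-9-[(2R,3S)-3-(hydroxymethyl)-2-methyloxiran-2-yl]-3-iodo-4-{[(2R)-2-methylbutanoyl]oxy}nona-2,6,8-trienoate
Product: 25 methyl (2Z,4S,6Z,8Z)-2-(acetoxymethyl)-6-{[tert-butyl(dimethyl)silyl]oxymethyl}-9-[(2R,3R)-3-formyl-2-methyloxiran-2-yl]-3-iodo-4-{[(2R)-2-methylbutanoyl]oxy}nona-2,6,8-trienoate
Conditions: Dess–Martin periodinane, NaHCO3, CH2Cl2, 0 °C
Reagents that add atoms: none
Why: Buffered Dess–Martin oxidation should convert the epoxy alcohol into the α,β-epoxy aldehyde without opening the dienyl epoxide or disturbing C5 (the descriptor at C5 changes only through the priority rules).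

Step 15
Reactants: 25 methyl (2Z,4S,6Z,8Z)-2-(acetoxymethyl)-6-{[tert-butyl(dimethyl)silyl]oxymethyl}-9-[(2R,3R)-3-formyl-2-methyloxiran-2-yl]-3-iodo-4-{[(2R)-2-methylbutanoyl]oxy}nona-2,6,8-trienoate
Product: 26 methyl (2Z,4S,6Z,8Z)-2-(acetoxymethyl)-9-[(2R,3R)-3-formyl-2-methyloxiran-2-yl]-6-(hydroxymethyl)-3-iodo-4-{[(2R)-2-methylbutanoyl]oxy}nona-2,6,8-trienoate
Conditions: HF·pyridine, pyridine, THF, 0 °C
Reagents that add atoms: none
Why: Pyridine-buffered fluoride desilylation should free the C14 allylic alcohol while the esters, the epoxide and the aldehyde survive.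

Step 16
Reactants: 26 methyl (2Z,4S,6Z,8Z)-2-(acetoxymethyl)-9-[(2R,3R)-3-formyl-2-methyloxiran-2-yl]-6-(hydroxymethyl)-3-iodo-4-{[(2R)-2-methylbutanoyl]oxy}nona-2,6,8-trienoate
Product: 27 methyl (2Z,4S)-2-(acetoxymethyl)-5-[(2S,3R)-3-{(Z)-2-[(2R,3R)-3-formyl-2-methyloxiran-2-yl]ethenyl}-2-(hydroxymethyl)oxiran-2-yl]-3-iodo-4-{[(2R)-2-methylbutanoyl]oxy}pent-2-enoate
Conditions: Ti(OiPr)4 (1.0 equiv), L-(+)-DIPT (1.2 equiv), TBHP (2 equiv), 4 Å MS, CH2Cl2, −20 °C
Reagents that add atoms: tert-butyl hydroperoxide, CC(C)(C)OO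
Why: A second Katsuki–Sharpless epoxidation, directed by O14 to C1=C10 only (the C2=C3 alkene has no allylic hydroxyl), should give the 1R,10S epoxide with L-(+)-tartrate; the titanium–tartrate system tolerates aldehydes, and the stoichiometric loading answers the slow Z-substituted substrate.

Step 17
Reactants: 27 methyl (2Z,4S)-2-(acetoxymethyl)-5-[(2S,3R)-3-{(Z)-2-[(2R,3R)-3-formyl-2-methyloxiran-2-yl]ethenyl}-2-(hydroxymethyl)oxiran-2-yl]-3-iodo-4-{[(2R)-2-methylbutanoyl]oxy}pent-2-enoate
Product: 30 CNP0108300.1 (target), via alkenylchromium 28 (not isolated), via chromium alkoxide 29 (not isolated)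
Conditions: CrCl2 (15 equiv), NiCl2 (2 mol %), DMSO/THF (3:1), rt, syringe-pump addition of 27 over 24 h (final 1 mM)
Reagents that add atoms: none
Why: Nozaki–Hiyama–Kishi macrocyclisation with in-situ lactonisation: zerovalent nickel (NiCl2 reduced by CrCl2) inserts into the C7–I bond, transmetalation to trivalent chromium gives alkenylchromium 28 with retention of the 7(11)Z geometry, 28 adds to the C6 aldehyde, and the chromium alkoxide 29 attacks the cis C12 methyl ester and expels methoxide. The closest known reaction type is the CrCl2/NiCl2 coupling of (Z)-β-iodoacrylates with aldehydes to butenolides, used here intramolecularly as in Nozaki–Hiyama–Kishi macrocyclisations. The ten-membered carbocycle closes by 10-exo-trig addition of C7 to the C6 carbonyl and the butenolide by 5-exo-trig acyl substitution of O6 at C12. The one new stereocentre, C6, is set by the adjacent C5 epoxide stereocentre (Felkin–Anh addition anti to the C5–O bond and past H5 gives the 5,6-anti, 6S carbinol), helped by the folding that the cis C2=C3 alkene and the two epoxides impose. The step needs ring closure to beat oligomerisation and the alkenyl metal to spare the allylic acetate, the vinyl epoxides, the C8 ester (β-elimination) and the free C14 hydroxyl; slow addition at about 1 mM, the rigid backbone and the low basicity and high aldehyde selectivity of alkenylchromium reagents should secure this.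

Compound list
1 | (2Z)-3-methylpent-2-en-4-yn-1-ol | OC/C=C(\C#C)C | starting material
2 | triethyl{[(2Z)-3-methylpent-2-en-4-yn-1-yl]oxy}silane | CC[Si](CC)(CC)OC/C=C(\C#C)C | intermediate
3 | lithium acetylide of 2 (not isolated) | CC[Si](CC)(CC)OC/C=C(\C#C[Li])C | intermediate
4 | tributyl[(3Z)-3-methyl-5-(triethylsilyloxy)pent-3-en-1-yn-1-yl]stannane | CC[Si](CC)(CC)OC/C=C(\C#C[Sn](CCCC)(CCCC)CCCC)C | intermediate
5 | alkenylzirconocene: (3Z)-1-(tributylstannyl)-1-[chlorobis(cyclopentadienyl)zirconio]-3-methyl-5-(triethylsilyloxy)penta-1,3-diene, tin cis to C3 (not isolated) | CC[Si](CC)(CC)OC/C=C(C)\C=C(/[Sn](CCCC)(CCCC)CCCC)[Zr](Cl)(C1C=CC=C1)C1C=CC=C1 | intermediate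
6 | tributyl[(1Z,3Z)-3-methyl-5-(triethylsilyloxy)penta-1,3-dien-1-yl]stannane (west fragment: C2–C6 and C15) | CC[Si](CC)(CC)OC/C=C(C)\C=C/[Sn](CCCC)(CCCC)CCCC | intermediate
7 | prop-2-yn-1-ol | C#CCO | starting material
8 | allylmagnesium bromide | C=CC[Mg]Br | starting material
9 | alkenylmagnesium chelate: 4-allyl-2,5-dihydro-1,2-oxamagnesole (not isolated) | C=CCC1=C[Mg]OC1 | intermediate
10 | (2Z)-2-(iodomethylidene)pent-4-en-1-ol | OC/C(CC=C)=C\I | intermediate
11 | tert-butyl{[(2Z)-2-(iodomethylidene)pent-4-en-1-yl]oxy}dimethylsilane | CC(C)(C)[Si](C)(C)OC/C(CC=C)=C\I | intermediate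
12 | diol: (4Z)-4-{[tert-butyl(dimethyl)silyl]oxymethyl}-5-iodopent-4-ene-1,2-diol, both C2 epimers (not isolated) | CC(C)(C)[Si](C)(C)OC/C(CC(O)CO)=C\I | intermediate
13 | (3Z)-3-{[tert-butyl(dimethyl)silyl]oxymethyl}-4-iodobut-3-enal | CC(C)(C)[Si](C)(C)OC/C(CC=O)=C\I | intermediate
14 | methyl prop-2-ynoate | C#CC(=O)OC | starting material
15 | alkynylzinc: methyl 3-(methylzincio)prop-2-ynoate (not isolated) | COC(=O)C#C[Zn]C | intermediate
16 | methyl (4S,6Z)-6-{[tert-butyl(dimethyl)silyl]oxymethyl}-4-hydroxy-7-iodohept-6-en-2-ynoate (east fragment: C1, C7–C12 and C14) | COC(=O)C#C[C@@H](O)C/C(CO[Si](C)(C)C(C)(C)C)=C/I | intermediate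
17 | methyl (4S,6Z,8Z,10Z)-6-{[tert-butyl(dimethyl)silyl]oxymethyl}-4-hydroxy-10-methyl-12-(triethylsilyloxy)dodeca-6,8,10-trien-2-ynoate | COC(=O)C#C[C@@H](O)C/C(CO[Si](C)(C)C(C)(C)C)=C/C=C\C(C)=C/CO[Si](CC)(CC)CC | intermediate
18 | magnesium iodoallenolate of 17: iodine on C7, allene C7=C11=C12, O–MgI on C12 (not isolated) | COC(O[Mg]I)=C=C(I)[C@@H](O)C/C(CO[Si](C)(C)C(C)(C)C)=C/C=C\C(C)=C/CO[Si](CC)(CC)CC | intermediate
19 | methyl (2Z,4S,6Z,8Z,10Z)-6-{[tert-butyl(dimethyl)silyl]oxymethyl}-4-hydroxy-2-(hydroxymethyl)-3-iodo-10-methyl-12-(triethylsilyloxy)dodeca-2,6,8,10-tetraenoate | COC(=O)/C(CO)=C(\I)[C@@H](O)C/C(CO[Si](C)(C)C(C)(C)C)=C/C=C\C(C)=C/CO[Si](CC)(CC)CC | intermediate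
20 | methyl (2Z,4S,6Z,8Z,10Z)-2-(acetoxymethyl)-6-{[tert-butyl(dimethyl)silyl]oxymethyl}-4-hydroxy-3-iodo-10-methyl-12-(triethylsilyloxy)dodeca-2,6,8,10-tetraenoate | COC(=O)/C(COC(C)=O)=C(\I)[C@@H](O)C/C(CO[Si](C)(C)C(C)(C)C)=C/C=C\C(C)=C/CO[Si](CC)(CC)CC | intermediate
21 | (2R)-2-methylbutanoic acid | CC[C@@H](C)C(=O)O | starting material
22 | methyl (2Z,4S,6Z,8Z,10Z)-2-(acetoxymethyl)-6-{[tert-butyl(dimethyl)silyl]oxymethyl}-3-iodo-10-methyl-4-{[(2R)-2-methylbutanoyl]oxy}-12-(triethylsilyloxy)dodeca-2,6,8,10-tetraenoate | COC(=O)/C(COC(C)=O)=C(\I)[C@@H](OC(=O)[C@H](C)CC)C/C(CO[Si](C)(C)C(C)(C)C)=C/C=C\C(C)=C/CO[Si](CC)(CC)CC | intermediate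
23 | methyl (2Z,4S,6Z,8Z,10Z)-2-(acetoxymethyl)-6-{[tert-butyl(dimethyl)silyl]oxymethyl}-12-hydroxy-3-iodo-10-methyl-4-{[(2R)-2-methylbutanoyl]oxy}dodeca-2,6,8,10-tetraenoate | COC(=O)/C(COC(C)=O)=C(\I)[C@@H](OC(=O)[C@H](C)CC)C/C(CO[Si](C)(C)C(C)(C)C)=C/C=C\C(C)=C/CO | intermediate
24 | methyl (2Z,4S,6Z,8Z)-2-(acetoxymethyl)-6-{[tert-butyl(dimethyl)silyl]oxymethyl}-9-[(2R,3S)-3-(hydroxymethyl)-2-methyloxiran-2-yl]-3-iodo-4-{[(2R)-2-methylbutanoyl]oxy}nona-2,6,8-trienoate | COC(=O)/C(COC(C)=O)=C(\I)[C@@H](OC(=O)[C@H](C)CC)C/C(CO[Si](C)(C)C(C)(C)C)=C/C=C\[C@@]1(C)O[C@H]1CO | intermediate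
25 | methyl (2Z,4S,6Z,8Z)-2-(acetoxymethyl)-6-{[tert-butyl(dimethyl)silyl]oxymethyl}-9-[(2R,3R)-3-formyl-2-methyloxiran-2-yl]-3-iodo-4-{[(2R)-2-methylbutanoyl]oxy}nona-2,6,8-trienoate | COC(=O)/C(COC(C)=O)=C(\I)[C@@H](OC(=O)[C@H](C)CC)C/C(CO[Si](C)(C)C(C)(C)C)=C/C=C\[C@@]1(C)O[C@H]1C=O | intermediate
26 | methyl (2Z,4S,6Z,8Z)-2-(acetoxymethyl)-9-[(2R,3R)-3-formyl-2-methyloxiran-2-yl]-6-(hydroxymethyl)-3-iodo-4-{[(2R)-2-methylbutanoyl]oxy}nona-2,6,8-trienoate | COC(=O)/C(COC(C)=O)=C(\I)[C@@H](OC(=O)[C@H](C)CC)C/C(CO)=C/C=C\[C@@]1(C)O[C@H]1C=O | intermediate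
27 | methyl (2Z,4S)-2-(acetoxymethyl)-5-[(2S,3R)-3-{(Z)-2-[(2R,3R)-3-formyl-2-methyloxiran-2-yl]ethenyl}-2-(hydroxymethyl)oxiran-2-yl]-3-iodo-4-{[(2R)-2-methylbutanoyl]oxy}pent-2-enoate (open-chain precursor of the key step) | COC(=O)/C(COC(C)=O)=C(\I)[C@@H](OC(=O)[C@H](C)CC)C[C@@]1(CO)O[C@@H]1/C=C\[C@@]1(C)O[C@H]1C=O | intermediate
28 | alkenylchromium: compound 27 with CrCl2 in place of iodine at C7 (not isolated) | COC(=O)/C(COC(C)=O)=C(\[Cr](Cl)Cl)[C@@H](OC(=O)[C@H](C)CC)C[C@@]1(CO)O[C@@H]1/C=C\[C@@]1(C)O[C@H]1C=O | intermediate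
29 | chromium alkoxide of the ring-closed hydroxy ester: ten-membered carbocycle, (6S)-O–CrCl2, exocyclic C7=C11 with CO2Me cis to C6 and CH2OAc cis to C8 (not isolated) | CC[C@@H](C)C(=O)O[C@H]1C[C@@]2(CO)O[C@@H]2/C=C\[C@@]2(C)O[C@H]2[C@@H](O[Cr](Cl)Cl)/C1=C(/COC(C)=O)C(=O)OC | intermediate
30 | CNP0108300.1: (1R,4R,5S,6S,8S,10S)-13-acetoxy-1,10:4,5-diepoxy-14-hydroxy-8-[(2R)-2-methylbutanoyloxy]germacra-2Z,7(11)-dien-12,6-olide | CC[C@@H](C)C(=O)O[C@H]1C[C@@]2(CO)O[C@@H]2/C=C\[C@@]2(C)O[C@H]2[C@H]2OC(=O)C(COC(C)=O)=C12 | target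

Total step count: 17. Longest linear sequence: 14 steps (steps 4–17, from prop-2-yn-1-ol); the west fragment (steps 1–3) joins at step 8.

Steps most likely to fail

Step 9. What may go wrong: the hydroxymethylation of the iodoallenolate may take place on the face syn to iodine instead of syn to C8. That gives the E alkene, which lactonises onto O8 and is lost. Fallback (sets out from 17, comes back at 19): the geometry is enforced by a temporary silicon tether instead of by chelation. O8 of 17 is silylated with (bromomethyl)chlorodimethylsilane and imidazole to the (bromomethyl)dimethylsilyl ether F1. LiI in DMF then exchanges bromide for iodide and adds iodide to C7 of the ynoate, and the allenolate is alkylated at C11 by the tethered halomethyl group (Michael-initiated ring closure). This can only give the six-membered oxasilacycle F2, in which C13 is cis to C8 and iodine cis to the ester. Tamao oxidation (H2O2, KF, KHCO3, THF/MeOH) cleaves the C13–Si and O8–Si bonds and returns diol 19.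

Step 17. What may go wrong: intermolecular coupling instead of ring closure, loss of the C8 carboxylate from the alkenylchromium by β-elimination to an allene, opening of the two vinyl epoxides by the Lewis-acidic chromium salts, or addition to the wrong face of the aldehyde. Fallback (sets out from 25, comes back at 30): ring closure and the second epoxidation change places, so that the cyclisation substrate carries one epoxide less and no free hydroxyl. Aldehyde 25 is cyclised under the same CrCl2/NiCl2 conditions to the macrocyclic dienyl butenolide F3 (1(10)Z,2Z-diene, 4,5-epoxide, 14-OTBS). HF·pyridine then frees the allylic alcohol F4. A Katsuki–Sharpless epoxidation with Ti(OiPr)4, L-(+)-DIPT and TBHP, now on the ring and still under reagent control, gives 30.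

Step 16. What may go wrong: epoxidation of the hindered, Z-substituted allylic alcohol may be slow and poorly face-selective, while the unprotected epoxy aldehyde is acetalised or opened by the titanium tartrate. Fallback (sets out from 22, comes back at 27): both epoxides are introduced before the aldehyde exists. HF·pyridine removes both silyl groups of 22 to give the 6,14-diol F5. One two-directional Katsuki–Sharpless epoxidation with Ti(OiPr)4, L-(+)-DET and TBHP (both allylic alcohols call for the same tartrate) gives the bis-epoxy diol F6. TEMPO/PhI(OAc)2 then oxidises only the less hindered C6 carbinol (the C14 carbinol is neopentylic) to 27.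

Further compounds
F1 | step 9 | (bromomethyl)dimethylsilyl ether of 17 at O8 | COC(=O)C#C[C@@H](O[Si](C)(C)CBr)C/C(CO[Si](C)(C)C(C)(C)C)=C/C=C\C(C)=C/CO[Si](CC)(CC)CC
F2 | step 9 | six-membered oxasilacycle: O8–SiMe2–C13 ring, iodine on C7, methyl ester on C11 | COC(=O)C1=C(I)[C@H](C/C(CO[Si](C)(C)C(C)(C)C)=C/C=C\C(C)=C/CO[Si](CC)(CC)CC)O[Si](C)(C)C1
F3 | step 17 | macrocyclic dienyl butenolide: target skeleton with C1=C10 alkene instead of the 1,10-epoxide and O14 as TBS ether | CC[C@@H](C)C(=O)O[C@H]1C/C(CO[Si](C)(C)C(C)(C)C)=C/C=C\[C@@]2(C)O[C@H]2[C@H]2OC(=O)C(COC(C)=O)=C12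
F4 | step 17 | allylic alcohol: F3 with free 14-hydroxyl | CC[C@@H](C)C(=O)O[C@H]1C/C(CO)=C/C=C\[C@@]2(C)O[C@H]2[C@H]2OC(=O)C(COC(C)=O)=C12
F5 | step 16 | 6,14-diol: compound 22 without both silyl groups | COC(=O)/C(COC(C)=O)=C(\I)[C@@H](OC(=O)[C@H](C)CC)C/C(CO)=C/C=C\C(C)=C/CO
F6 | step 16 | bis-epoxy diol: (1R,10S)- and (4R,5S)-epoxides, free 6- and 14-hydroxyls | COC(=O)/C(COC(C)=O)=C(\I)[C@@H](OC(=O)[C@H](C)CC)C[C@@]1(CO)O[C@@H]1/C=C\[C@@]1(C)O[C@H]1CO
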